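Everything rests on cutting C3–C3a of the dihydrofuran ring (O1–C2–C3–C3a–C7a). C3 carries only H and CH3, so it is read as the inner carbon of a vinyl group, and C3a, ortho to O1, as an aryl radical. The precursor is thus an open, enantioenriched 2-iodoaryl 1-arylallyl ether, made by Ir-catalysed allylic etherification. One 5-exo-trig radical cyclisation closes the ring, turns =CH2 into the C3 methyl group and sets C3 trans to C2. The still flat carbocycle is dearomatised afterwards. IBX gives the 5,6-quinone, catalyst-controlled allylboration of its non-vinylogous C5 carbonyl sets C5, and O-methylation gives the target.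

Key step: step 4

Assumption: the catalyst antipode named in step 3 is the one expected to give the drawn configuration. The catalyst of step 7 is used as the enantiomer that delivers 13. Both antipodes of each are commercial, so a reversed sense of induction in step 3 is corrected by exchanging the antipode and nothing else changes. Benzofuran numbering (O1, C2, C3, C3a, C4–C7, C7a) is also used for the corresponding atoms of open precursors.

Step 1
Reactants: 1 (E)-3-(3,4-dimethoxyphenyl)prop-2-en-1-ol
Product: 2 (E)-3-(3,4-dimethoxyphenyl)allyl methyl carbonate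
Conditions: ClCO2Me, pyridine, CH2Cl2, 0 °C to rt
Reagents that add atoms: methyl chloroformate, COC(=O)Cl
Why: Carbonate formation by acylation of the primary allylic alcohol with a chloroformate installs the leaving group for the π-allyl chemistry and leaves the E-alkene untouched; no stereocentre is formed.

Step 2
Reactants: 3 4-iodoresorcinol
Product: 4 2-iodo-5-(triisopropylsilyloxy)phenol
Conditions: TIPSCl (1 equiv), imidazole, DMF, 0 °C
Reagents that add atoms: triisopropylsilyl chloride, CC(C)[Si](Cl)(C(C)C)C(C)C
Why: Sterically controlled mono-silylation: the bulky silyl chloride should take the open OH para to iodine and leave free the OH flanked by iodine, which is the oxygen that becomes O1.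

Step 3
Reactants: 2 (E)-3-(3,4-dimethoxyphenyl)allyl methyl carbonate; 4 2-iodo-5-(triisopropylsilyloxy)phenol
Product: 6 (R)-{3-[1-(3,4-dimethoxyphenyl)allyloxy]-4-iodophenoxy}triisopropylsilane, via lithium aryloxide 5 (not isolated)
Conditions: 4, LiHMDS, THF, 0 °C; then 2, [Ir(cod)Cl]2 (2 mol %), (Ra,Rc,Rc)-binaphthol-derived N,N-bis(1-phenylethyl)phosphoramidite (4 mol %), THF, rt to 50 °C; aqueous work-up, Et3N-deactivated silica
Reagents that add atoms: none
Why: Iridium-catalysed asymmetric allylic etherification of a linear cinnamyl-type carbonate with a lithium aryloxide: the aryloxide attacks the aryl-substituted terminus of the π-allyl complex of the cyclometalated Ir-phosphoramidite catalyst, which should give the branched ether, and the ligand sets C2 as R.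

Step 4
Reactants: 6 (R)-{3-[1-(3,4-dimethoxyphenyl)allyloxy]-4-iodophenoxy}triisopropylsilane
Product: 9 (2R,3R)-2-(3,4-dimethoxyphenyl)-3-methyl-6-(triisopropylsilyloxy)-2,3-dihydrobenzofuran, via aryl radical 7 (not isolated), via primary alkyl radical 8 (not isolated)
Conditions: (Me3Si)3SiH (slow addition), Et3B (0.2 equiv), air, toluene, 0 °C
Reagents that add atoms: none
Why: Et3B/O2 starts a chain in which (Me3Si)3Si• abstracts iodine from 6, the σ-aryl radical 7 centred on C3a adds to the inner vinyl carbon (the future C3), and the primary radical 8 takes H from the silane, so that the former =CH2 becomes the C3 methyl group in the same event that makes C3–C3a. The closest known reaction type is the reductive aryl-radical cyclisation of o-halophenyl allyl ethers to 3-methyl-2,3-dihydrobenzofurans. The ring O1–C2–C3–C3a–C7a closes in the 5-exo-trig mode. C3 is the only new stereocentre and is controlled by C2: in the chair-like 5-exo transition state the veratryl group sits pseudo-equatorial and the =CH2 terminus turns away from it, which should give the 2,3-trans (2R,3R) product, while C2 is not touched; any cis isomer is removed by chromatography and not epimerised at C2, since that would feed the enantiomeric trans series. The step needs 5-exo closure to beat 6-endo closure, attack on the veratryl ring and direct reduction of 7, which the very fast closure of o-allyloxyaryl radicals and the slow silane addition secure, and it needs 0 °C so that neither aromatic Claisen rearrangement nor ionisation of the doubly activated C2–O1 bond intervenes. Placing the radical on the arene and not on C3 also avoids any C3-centred metal or radical species β to the aryloxy group, so that β-elimination of the phenol cannot occur.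

Step 5
Reactants: 9 (2R,3R)-2-(3,4-dimethoxyphenyl)-3-methyl-6-(triisopropylsilyloxy)-2,3-dihydrobenzofuran
Product: 10 (2R,3R)-2-(3,4-dimethoxyphenyl)-3-methyl-2,3-dihydrobenzofuran-6-ol
Conditions: TBAF, AcOH, THF, 0 °C
Reagents that add atoms: none
Why: Fluoride-induced cleavage of the aryl silyl ether (desilylation), buffered with acetic acid so that no free phenoxide is present; C2 and C3 are not affected.

Step 6
Reactants: 10 (2R,3R)-2-(3,4-dimethoxyphenyl)-3-methyl-2,3-dihydrobenzofuran-6-ol
Product: 11 (2R,3R)-2-(3,4-dimethoxyphenyl)-3-methyl-2,3-dihydrobenzofuran-5,6-dione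
Conditions: IBX (1.1 equiv), DMF, rt; used at once
Reagents that add atoms: IBX (2-iodoxybenzoic acid), O=C1OI(=O)(O)c2ccccc12
Why: IBX ortho-oxygenation of a phenol to the o-quinone: oxygen is passed within the aryloxy-iodane to the open ortho carbon C5 (para to O1) and not to C7, which lies between two oxygens, and neutral aprotic conditions with prompt use of 11 hold back its tautomerisation to a quinone methide, which would endanger C3.

Step 7
Reactants: 11 (2R,3R)-2-(3,4-dimethoxyphenyl)-3-methyl-2,3-dihydrobenzofuran-5,6-dione
Product: 13 (2R,3R,5S)-5-allyl-2-(3,4-dimethoxyphenyl)-5-hydroxy-3-methyl-2,3-dihydrobenzofuran-6(5H)-one, via borate ester 12 (not isolated)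
Conditions: allylB(Oi-Pr)2, 3,3′-Br2-BINOL (15 mol %, whichever enantiomer gives 5S), PhCF3/toluene, −35 °C; aqueous work-up
Reagents that add atoms: allyldiisopropoxyborane, C=CCB(OC(C)C)OC(C)C
Why: Proposed new method: chiral-diol-catalysed asymmetric allylboration, known for aryl and alkenyl ketones and akin to catalytic allylations of isatins, is extended to an o-quinone; ligand exchange puts the binaphthol on boron, the more electrophilic C5=O binds and receives allyl through a closed chair transition state (1,2 and not 1,4 or 1,6), C6=O stays inert because it is a vinylogous ester through C7=C7a–O1 just as the amide carbonyl of isatin stays inert, and the catalyst rather than the remote C2/C3 centres directs allyl to the Re face of C5 (the face of the C2 aryl group) to give 5S.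

Step 8
Reactants: 13 (2R,3R,5S)-5-allyl-2-(3,4-dimethoxyphenyl)-5-hydroxy-3-methyl-2,3-dihydrobenzofuran-6(5H)-one
Product: 14 (2R,3R,5S)-5-allyl-2-(3,4-dimethoxyphenyl)-5-methoxy-3-methyl-2,3-dihydrobenzofuran-6(5H)-one
Conditions: MeI (excess), Ag2O, 4 Å MS, CH2Cl2, rt, dark
Reagents that add atoms: iodomethane, CI
Why: Purdie methylation (MeI/Ag2O) alkylates the tertiary OH without a free alkoxide, which avoids anionic oxy-Cope and α-ketol shifts, does not break the C5–O bond and so keeps 5S, and is run at room temperature because 6-allylcyclohexa-2,4-dienones are prone to [3,3] shifts on heating.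

Compound list
1 | (E)-3-(3,4-dimethoxyphenyl)prop-2-en-1-ol | OC/C=C/c1ccc(OC)c(OC)c1 | starting material
2 | (E)-3-(3,4-dimethoxyphenyl)allyl methyl carbonate | COC(=O)OC/C=C/c1ccc(OC)c(OC)c1 | intermediate
3 | 4-iodoresorcinol | Oc1ccc(I)c(O)c1 | starting material
4 | 2-iodo-5-(triisopropylsilyloxy)phenol | CC(C)[Si](Oc1ccc(I)c(O)c1)(C(C)C)C(C)C | intermediate
5 | lithium 2-iodo-5-(triisopropylsilyloxy)phenoxide | [Li+].[O-]c1cc(O[Si](C(C)C)(C(C)C)C(C)C)ccc1I | intermediate
6 | (R)-{3-[1-(3,4-dimethoxyphenyl)allyloxy]-4-iodophenoxy}triisopropylsilane | CC(C)[Si](Oc1ccc(I)c(c1)O[C@@H](c1ccc(OC)c(OC)c1)C=C)(C(C)C)C(C)C | intermediate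
7 | aryl σ-radical at C3a formed from 6 by loss of iodine | CC(C)[Si](Oc1cc[c]c(c1)O[C@@H](c1ccc(OC)c(OC)c1)C=C)(C(C)C)C(C)C | intermediate
8 | [(2R,3R)-2-(3,4-dimethoxyphenyl)-6-(triisopropylsilyloxy)-2,3-dihydrobenzofuran-3-yl]methyl radical | CC(C)[Si](Oc1ccc2c(c1)O[C@@H](c1ccc(OC)c(OC)c1)[C@@H]2[CH2])(C(C)C)C(C)C | intermediate
9 | (2R,3R)-2-(3,4-dimethoxyphenyl)-3-methyl-6-(triisopropylsilyloxy)-2,3-dihydrobenzofuran | CC(C)[Si](Oc1ccc2c(c1)O[C@@H](c1ccc(OC)c(OC)c1)[C@@H]2C)(C(C)C)C(C)C | intermediate
10 | (2R,3R)-2-(3,4-dimethoxyphenyl)-3-methyl-2,3-dihydrobenzofuran-6-ol | Oc1ccc2c(c1)O[C@@H](c1ccc(OC)c(OC)c1)[C@@H]2C | intermediate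
11 | (2R,3R)-2-(3,4-dimethoxyphenyl)-3-methyl-2,3-dihydrobenzofuran-5,6-dione | O=C1C=C2C(=CC1=O)O[C@@H](c1ccc(OC)c(OC)c1)[C@@H]2C | intermediate
12 | diisopropyl borate ester of quinol 13 (boron on the C5 oxygen) | C=CC[C@]1(OB(OC(C)C)OC(C)C)C=C2C(=CC1=O)O[C@@H](c1ccc(OC)c(OC)c1)[C@@H]2C | intermediate
13 | (2R,3R,5S)-5-allyl-2-(3,4-dimethoxyphenyl)-5-hydroxy-3-methyl-2,3-dihydrobenzofuran-6(5H)-one | C=CC[C@]1(O)C=C2C(=CC1=O)O[C@@H](c1ccc(OC)c(OC)c1)[C@@H]2C | intermediate
14 | (2R,3R,5S)-5-allyl-2-(3,4-dimethoxyphenyl)-5-methoxy-3-methyl-2,3-dihydrobenzofuran-6(5H)-one | C=CC[C@]1(OC)C=C2C(=CC1=O)O[C@@H](c1ccc(OC)c(OC)c1)[C@@H]2C | target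

Total step count: 8. Longest linear sequence: 7 steps (3 → 4 → 6 → 9 → 10 → 11 → 13 → 14).

Steps most likely to fail

Step 7. The flat quinone may be attacked with poor facial discrimination at C5. An uncatalysed background addition may erode the selectivity. Quinone 11 may also tautomerise to a quinone methide before it reacts. The fallback uses known chemistry and avoids the quinone altogether. It sets out from phenol 10. Bromination with NBS at C5 (ortho to OH, para to O1) gives the 5-bromophenol F1. Stille coupling with allyltributylstannane gives the 5-allylphenol F2. Copper(I)/sparteine/O2-mediated asymmetric hydroxylative dearomatisation of the lithium phenolate of F2 at −78 °C, a reaction type known for 2-alkylphenols, places OH on the allyl-bearing C5. This comes back to the route at quinol 13. The dearomatising bond is then C5–O instead of C5–C.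

Step 8. Alkylation of the hindered, hydrogen-bonded tertiary OH may be so slow that [3,3] shifts of the allyl group, an α-ketol shift or Diels–Alder dimerisation take over. The fallback sets out from quinone 11 and skips 13. A three-component Hosomi–Sakurai reaction (MeOSiMe3, allylSiMe3, catalytic TMSOTf, CH2Cl2, −78 °C) forms the C5 methoxy-oxocarbenium ion and traps it with the allylsilane. It comes back at 14, which forms together with the C5 epimer F3 and is separated from it by chromatography. No tertiary alcohol has to be alkylated, at the price of catalyst control at C5.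

Step 3. The electron-rich branched ether may re-ionise on iridium, with loss of enantiomeric purity and drift to the linear ether, or the hindered o-iodophenoxide may attack too slowly. The fallback sets out from phenol 4. Addition of vinylmagnesium bromide to commercial 3,4-dimethoxybenzaldehyde gives the racemic allylic alcohol F4. Lipase (CAL-B)/vinyl acetate kinetic resolution leaves the (S)-alcohol F5 and removes the (R)-acetate F6. A Mitsunobu reaction of F5 with 4 (DIAD, PPh3, toluene, −20 °C) forms the C2–O1 bond with inversion and comes back at ether 6.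

Further compounds
F1 | step 7 | (2R,3R)-5-bromo-2-(3,4-dimethoxyphenyl)-3-methyl-2,3-dihydrobenzofuran-6-ol | Oc1c(Br)cc2c(c1)O[C@@H](c1ccc(OC)c(OC)c1)[C@@H]2C
F2 | step 7 | (2R,3R)-5-allyl-2-(3,4-dimethoxyphenyl)-3-methyl-2,3-dihydrobenzofuran-6-ol | C=CCc1cc2c(cc1O)O[C@@H](c1ccc(OC)c(OC)c1)[C@@H]2C
F3 | step 8 | (2R,3R,5R)-5-allyl-2-(3,4-dimethoxyphenyl)-5-methoxy-3-methyl-2,3-dihydrobenzofuran-6(5H)-one | C=CC[C@@]1(OC)C=C2C(=CC1=O)O[C@@H](c1ccc(OC)c(OC)c1)[C@@H]2C
F4 | step 3 | rac-1-(3,4-dimethoxyphenyl)prop-2-en-1-ol | C=CC(O)c1ccc(OC)c(OC)c1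
F5 | step 3 | (S)-1-(3,4-dimethoxyphenyl)prop-2-en-1-ol | O[C@H](c1ccc(OC)c(OC)c1)C=C
F6 | step 3 | (R)-1-(3,4-dimethoxyphenyl)allyl acetate | CC(=O)O[C@@H](c1ccc(OC)c(OC)c1)C=C
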